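**Retrosynthetic overview**

1. Ciwujiatone (7S,8R,8'R; 8-CH2OH and 8'-aroyl cis) ⇐ oxidative opening of ring B of (7S,8R,7'S,8'R)-syringaresinol: hydride loss at C7', quinone methide, hydration, hemiketal collapse. The cis-fused bicycle fixes the epimerisable C8' centre.
2. Syringaresinol ⇐ two quinone-methide oxa-cyclisations of an acyclic 8–8'-linked diol: ring A (C7–O–C9', kept in the target) first, ring B (C7'–O–C9, transient) second. The quinone methides come from DDQ dehydrogenation, and all three oxidations run in one flask.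
3. (8R,8'R)-Diol ⇐ LiAlH4 reduction of a (2R,3R)-2,3-dibenzylsuccinyl bis-imide.
4. Bis-imide ⇐ auxiliary-controlled oxidative 8–8' homocoupling of a dihydrosinapoyl imide enolate (sets C8 and C8').
5. Imide ⇐ sinapic acid + (S)-4-isopropyloxazolidin-2-one.

Assumption: the SMILES is read as (7S,8R,8'R) in lignan numbering (C7 = aryl-bearing ring carbon, C8 = CH2OH-bearing carbon, C8' = aroyl-bearing carbon, C9' = ring CH2, C7' = C=O); this corresponds to ring-opened (7S,8R,7'S,8'R)-syringaresinol.

**Route**

Step 1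
Reactants: 1 sinapic acid [(E)-3-(4-hydroxy-3,5-dimethoxyphenyl)prop-2-enoic acid]
Product: 2 dihydrosinapic acid [3-(4-hydroxy-3,5-dimethoxyphenyl)propanoic acid]
Conditions: H2 (1 atm), 10% Pd/C, MeOH, rt
Reagents that add atoms: none
Why: Heterogeneous catalytic hydrogenation saturates only the conjugated C=C (arene, phenol and acid are inert at 1 atm); no stereocentre is formed.

Step 2
Reactants: 2 dihydrosinapic acid; 3 (S)-4-isopropyloxazolidin-2-one
Product: 6 (S)-3-{3-[3,5-dimethoxy-4-(pivaloyloxy)phenyl]propanoyl}-4-isopropyloxazolidin-2-one, via mixed anhydride 4 (not isolated), via phenolic imide 5 (not isolated)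
Conditions: PivCl (1.05 equiv), Et3N (3.5 equiv), THF, −20 °C; LiCl (1.1 equiv), 3 (1.0 equiv), rt; then PivCl (1.3 equiv), DMAP (10 mol%), rt
Reagents that add atoms: pivaloyl chloride, CC(C)(C)C(=O)Cl
Why: Mixed-anhydride N-acylation of the oxazolidinone (LiCl/Et3N protocol) followed in the same flask by DMAP-catalysed O-pivaloylation of the hindered phenol, which must be masked before enolate oxidation; the auxiliary stereocentre is untouched.

Step 3
Reactants: 6 (two molecules)
Product: 8 (2R,3R)-2,3-bis[3,5-dimethoxy-4-(pivaloyloxy)benzyl]-1,4-bis[(S)-4-isopropyl-2-oxooxazolidin-3-yl]butane-1,4-dione, via lithium Z-enolate 7 (not isolated)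
Conditions: LiN(iPr)2 (1.1 equiv, commercial solution), THF, −78 °C; TiCl4 (1.1 equiv), −78 °C → rt
Reagents that add atoms: none
Why: Oxidative homocoupling of a chelated Z-imide enolate (Kise coupling): TiCl4 forms the titanium enolate, which is oxidised by one electron as tetravalent titanium falls to trivalent titanium, and both α-carbons bond on the face opposite the isopropyl group to give the (R,R)-dimer, freed from minor meso and (S,S) isomers by crystallisation.

Step 4
Reactants: 8
Product: 9 (2R,3R)-2,3-bis(4-hydroxy-3,5-dimethoxybenzyl)butane-1,4-diol [(8R,8'R)-5,5'-dimethoxysecoisolariciresinol]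
Conditions: LiAlH4 (6 equiv), THF, 0 °C → rt; aq. KNaC4H4O6 work-up
Reagents that add atoms: none
Why: Hydride reduction cleaves both exocyclic imide carbonyls to CH2OH and both aryl pivalates to phenols in one operation; reduction is faster than enolisation, so C8 and C8' keep their configuration.

Step 5
Reactants: 9
Product: 16 ciwujiatone [(7S,8R,8'R)-target], via first quinone methide 10 (not isolated), via dimethoxylariciresinol 11 (not isolated), via second quinone methide 12 (not isolated), via syringaresinol 13 (not isolated), via third quinone methide 14 (not isolated), via hemiketal 15 (not isolated)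
Conditions: DDQ (2.0 equiv), 1,4-dioxane/aq. KH2PO4–Na2HPO4 buffer pH 7 (10:1), 0 °C → rt; then DDQ (1.0 equiv, slow addition), rt
Reagents that add atoms: water, O
Why: Proposed new method: three successive DDQ hydride abstractions in one flask — (i) a benzylic C7–H of the 4-alkyl-2,6-dimethoxyphenol gives p-quinone methide 10, which the 9'-OH captures by 5-exo oxa-1,6-addition to close ring A with the aryl group trans to the C8 substituent (C7 = S, controlled by C8); (ii) the same sequence at C7' with the 9-OH closes ring B as the cis-fused furofuran 13 with the aryl group exo; (iii) hydride loss from a benzylic ether C–H gives the O-substituted quinone methide 14, water adds, and hemiketal 15 opens ring B to the aryl ketone with C8' held cis by the bicyclic precursor; the closest known reactions are DDQ or Ag2O oxidative cyclisation of dibenzylbutanediols to 7,9'-epoxylignans and furofurans, and DDQ oxidation of resinol units to ring-opened benzylic ketones.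

**Compound list**

1 | sinapic acid | COc1cc(/C=C/C(=O)O)cc(OC)c1O | starting material
2 | dihydrosinapic acid | COc1cc(CCC(=O)O)cc(OC)c1O | intermediate
3 | (S)-4-isopropyloxazolidin-2-one | CC(C)[C@H]1COC(=O)N1 | starting material
4 | 3-(4-hydroxy-3,5-dimethoxyphenyl)propanoic pivalic anhydride (in flask) | COc1cc(CCC(=O)OC(=O)C(C)(C)C)cc(OC)c1O | intermediate
5 | (S)-3-[3-(4-hydroxy-3,5-dimethoxyphenyl)propanoyl]-4-isopropyloxazolidin-2-one (in flask) | COc1cc(CCC(=O)N2[C@@H](C(C)C)COC2=O)cc(OC)c1O | intermediate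
6 | (S)-3-{3-[3,5-dimethoxy-4-(pivaloyloxy)phenyl]propanoyl}-4-isopropyloxazolidin-2-one | COc1cc(CCC(=O)N2[C@@H](C(C)C)COC2=O)cc(OC)c1OC(=O)C(C)(C)C | intermediate
7 | lithium (Z)-enolate of 6 (in flask) | COc1cc(C/C=C(\O[Li])N2[C@@H](C(C)C)COC2=O)cc(OC)c1OC(=O)C(C)(C)C | intermediate
8 | (2R,3R)-2,3-bis[3,5-dimethoxy-4-(pivaloyloxy)benzyl]-1,4-bis[(S)-4-isopropyl-2-oxooxazolidin-3-yl]butane-1,4-dione | O=C(N1[C@@H](C(C)C)COC1=O)[C@H](Cc1cc(OC)c(OC(=O)C(C)(C)C)c(OC)c1)[C@@H](Cc1cc(OC)c(OC(=O)C(C)(C)C)c(OC)c1)C(=O)N1[C@@H](C(C)C)COC1=O | intermediate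
9 | (2R,3R)-2,3-bis(4-hydroxy-3,5-dimethoxybenzyl)butane-1,4-diol | OC[C@H](Cc1cc(OC)c(O)c(OC)c1)[C@@H](Cc1cc(OC)c(O)c(OC)c1)CO | intermediate
10 | C7 p-quinone methide of 9 (in flask) | OC[C@H](C=C1C=C(OC)C(=O)C(OC)=C1)[C@@H](Cc1cc(OC)c(O)c(OC)c1)CO | intermediate
11 | (7S,8R,8'R)-5,5'-dimethoxylariciresinol, ring A closed (in flask) | COc1cc(C[C@H]2CO[C@H](c3cc(OC)c(O)c(OC)c3)[C@H]2CO)cc(OC)c1O | intermediate
12 | C7' p-quinone methide of 11 (in flask) | COC1=CC(=C[C@H]2CO[C@H](c3cc(OC)c(O)c(OC)c3)[C@H]2CO)C=C(OC)C1=O | intermediate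
13 | (7S,8R,7'S,8'R)-syringaresinol, rings A and B closed (in flask) | COc1cc([C@H]2OC[C@H]3[C@@H]2CO[C@@H]3c4cc(OC)c(O)c(OC)c4)cc(OC)c1O | intermediate
14 | C7' O-substituted p-quinone methide of 13 (in flask) | COC1=CC(=C2OC[C@H]3[C@@H]2CO[C@@H]3c4cc(OC)c(O)c(OC)c4)C=C(OC)C1=O | intermediate
15 | 7'-hydroxysyringaresinol, bicyclic hemiketal, C7' epimers (in flask) | COc1cc(C2(O)OC[C@H]3[C@@H]2CO[C@@H]3c4cc(OC)c(O)c(OC)c4)cc(OC)c1O | intermediate
16 | ciwujiatone, (4-hydroxy-3,5-dimethoxyphenyl)[(3R,4R,5S)-5-(4-hydroxy-3,5-dimethoxyphenyl)-4-(hydroxymethyl)oxolan-3-yl]methanone | COc1cc(C(=O)[C@H]2CO[C@H](c3cc(OC)c(O)c(OC)c3)[C@H]2CO)cc(OC)c1O | target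

**Step count and risks**

Total steps: 5. Longest linear sequence: 5 (1 → 2 → 6 → 8 → 9 → 16).

Most likely to fail:

- **Step 5 (triple DDQ cascade).** The third oxidation competes with a fourth one (C7–H of 16, leading to the 1,4-diketone), so 16 cannot exceed about half of the material; unreacted 13 is recyclable. Acid from the reduced quinone could also divert quinone methide 10 into Friedel–Crafts closure (aryltetralin) or epimerise C8', hence the pH 7 buffer and base-free work-up. Fallback: set out from 9 with only 2.0 equiv DDQ and isolate 13. Acetylate one phenol (Ac2O 1.0 equiv, pyridine, 0 °C; diacetate and unreacted 13 are recycled) to give mono-O-acetylsyringaresinol F1. DDQ (1.2 equiv, wet dioxane) can then form a quinone methide only on the half with the free phenol and gives 4-O-acetylciwujiatone F2 without the statistical ceiling. NH4OAc in aqueous MeOH at rt removes the aryl acetate under near-neutral conditions and returns to the route at 16.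

- **Step 3 (oxidative enolate homocoupling).** Yield and (R,R) selectivity may drop with this electron-rich, pivalate-bearing substrate (acyl transfer to the enolate, meso dimer). Fallback: give up auxiliary control and set out from 1. H2SO4/MeOH gives methyl sinapate F3, and iBu2AlH (toluene, −78 → 0 °C) gives sinapyl alcohol F4. Trametes versicolor laccase/O2 (acetate buffer pH 5/acetone) dimerises it by 8–8' radical coupling and double oxa-cyclisation to rac-syringaresinol F5. Preparative chromatography on an amylose tris(3,5-dimethylphenylcarbamate) phase delivers the (7S,8R,7'S,8'R) enantiomer, which is 13. The route is rejoined at 13, which is taken to 16 by the last oxidation of step 5 (1.0 equiv DDQ).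

- **Step 2 (one-pot acylation with a free phenol present).** The phenol may be acylated by mixed anhydride 4 (oligoesters) before the oxazolidinone reacts. Fallback: protect first, then acylate. Set out from 2; Schotten–Baumann pivaloylation (PivCl, 2 M aq. NaOH, 0 °C) gives 3-[3,5-dimethoxy-4-(pivaloyloxy)phenyl]propanoic acid F6, which is isolated. PivCl/Et3N (THF, −20 °C) converts it into its mixed pivalic anhydride F7, and LiCl/3 at rt gives 6, where the route is rejoined.

**Further compounds**

F1 | step 5 | mono-O-acetyl-(7S,8R,7'S,8'R)-syringaresinol | COc1cc([C@H]2OC[C@H]3[C@@H]2CO[C@@H]3c4cc(OC)c(OC(C)=O)c(OC)c4)cc(OC)c1O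
F2 | step 5 | 4-O-acetylciwujiatone (acetate on the C7 aryl ring) | COc1cc(C(=O)[C@H]2CO[C@H](c3cc(OC)c(OC(C)=O)c(OC)c3)[C@H]2CO)cc(OC)c1O
F3 | step 3 | methyl sinapate | COC(=O)/C=C/c1cc(OC)c(O)c(OC)c1
F4 | step 3 | sinapyl alcohol | OC/C=C/c1cc(OC)c(O)c(OC)c1
F5 | step 3 | rac-syringaresinol (1:1 mixture of both enantiomers) | COc1cc([C@H]2OC[C@H]3[C@@H]2CO[C@@H]3c4cc(OC)c(O)c(OC)c4)cc(OC)c1O.COc1cc([C@@H]2OC[C@@H]3[C@H]2CO[C@H]3c4cc(OC)c(O)c(OC)c4)cc(OC)c1O
F6 | step 2 | 3-[3,5-dimethoxy-4-(pivaloyloxy)phenyl]propanoic acid | COc1cc(CCC(=O)O)cc(OC)c1OC(=O)C(C)(C)C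
F7 | step 2 | 3-[3,5-dimethoxy-4-(pivaloyloxy)phenyl]propanoic pivalic anhydride | COc1cc(CCC(=O)OC(=O)C(C)(C)C)cc(OC)c1OC(=O)C(C)(C)C
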